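**Retrosynthetic overview**
1. Target 17 ⇐ 16 (aryl silyl ether cleavage) ⇐ 15 (enoate to allylic alcohol) ⇐ 14 (reductive removal of the auxiliary; the imide carbon becomes C9H2OH).
2. Key C7–C8 bond: intermolecular Evans syn-aldol between the Z-dibutylboron enolate of aryloxyacetyl imide 11 and aldehyde 2; both stereocentres are set in this step.
3. 11 ⇐ acid 8 + (R)-4-benzyl-2-oxazolidinone 9; 8 ⇐ syringaldehyde 3 (O-alkylation, Wittig olefination, tert-butyl ester cleavage); 2 ⇐ vanillin 1.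
4. No ring is formed: ring A is bought as vanillin and ring B as syringaldehyde.

Assumption: the SMILES is read as the (7S,8S) threo isomer, i.e. (1S,2S) in the propane-1,3-diol name; in the zigzag drawing this is the 2,3-syn aldol pattern.

**Route**

Step 1
Reactants: 1 vanillin
Product: 2 3-methoxy-4-(triisopropylsilyloxy)benzaldehyde
Conditions: TIPSCl, imidazole, DMF, rt
Reagents that add atoms: triisopropylsilyl chloride, CC(C)[Si](Cl)(C(C)C)C(C)C
Why: Imidazole-promoted O-silylation of the phenol gives a robust aryl silyl ether that survives the boron aldol, hydride reductions and is removable without touching the alkene.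

Step 2
Reactants: 3 syringaldehyde; 4 tert-butyl bromoacetate
Product: 5 tert-butyl 2-(4-formyl-2,6-dimethoxyphenoxy)acetate
Conditions: K2CO3, DMF, 60 °C
Reagents that add atoms: none
Why: Williamson ether synthesis; the acidic para-formyl phenoxide displaces the activated primary bromide cleanly.

Step 3
Reactants: 5 tert-butyl 2-(4-formyl-2,6-dimethoxyphenoxy)acetate; 6 methyl (triphenylphosphoranylidene)acetate
Product: 7 methyl (E)-3-[4-(2-tert-butoxy-2-oxoethoxy)-3,5-dimethoxyphenyl]prop-2-enoate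
Conditions: toluene, 90 °C
Reagents that add atoms: none
Why: Wittig olefination with a stabilised ylide gives the E-enoate under base-free conditions that leave the tert-butyl ester untouched.

Step 4
Reactants: 7 methyl (E)-3-[4-(2-tert-butoxy-2-oxoethoxy)-3,5-dimethoxyphenyl]prop-2-enoate
Product: 8 2-{2,6-dimethoxy-4-[(E)-3-methoxy-3-oxoprop-1-enyl]phenoxy}acetic acid
Conditions: CF3CO2H/CH2Cl2 (1:4), rt
Reagents that add atoms: none
Why: Acid-mediated tert-butyl ester cleavage (loss of isobutene) is orthogonal to the methyl enoate.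

Step 5
Reactants: 8 2-{2,6-dimethoxy-4-[(E)-3-methoxy-3-oxoprop-1-enyl]phenoxy}acetic acid; 9 (R)-4-benzyl-2-oxazolidinone
Product: 11 (R)-4-benzyl-3-(2-{2,6-dimethoxy-4-[(E)-3-methoxy-3-oxoprop-1-enyl]phenoxy}acetyl)oxazolidin-2-one, via mixed pivalic anhydride 10 (not isolated)
Conditions: PivCl, Et3N, THF, −20 °C; then 9, LiCl, −20 °C → rt
Reagents that add atoms: pivaloyl chloride, CC(C)(C)C(Cl)=O (its acyl group is carried only by intermediate 10 and is lost again on the way to 11)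
Why: N-acylation of the oxazolidinone through a mixed anhydride (LiCl/Et3N protocol) occurs at the unhindered aryloxyacetyl carbonyl and avoids strong base near the enoate.

Step 6
Reactants: 11 (R)-4-benzyl-3-(2-{2,6-dimethoxy-4-[(E)-3-methoxy-3-oxoprop-1-enyl]phenoxy}acetyl)oxazolidin-2-one; 2 3-methoxy-4-(triisopropylsilyloxy)benzaldehyde
Product: 14 (R)-4-benzyl-3-[(2R,3S)-2-{2,6-dimethoxy-4-[(E)-3-methoxy-3-oxoprop-1-enyl]phenoxy}-3-hydroxy-3-(3-methoxy-4-triisopropylsilyloxyphenyl)propanoyl]oxazolidin-2-one, via dibutylboron Z-enolate 12 (not isolated), via dibutylboron aldolate 13 (not isolated)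
Conditions: Bu2BOTf, iPr2NEt, CH2Cl2, −78 → 0 °C; then 2, −78 → 0 °C; then pH 7 buffer (NaH2PO4/Na2HPO4), MeOH, 30% H2O2, 0 °C
Reagents that add atoms: dibutylboron triflate, CCCCB(CCCC)OS(=O)(=O)C(F)(F)F (its Bu2B group is carried only by intermediates 12 and 13)
Why: Evans syn-aldol: the Z-boron enolate reacts through a Zimmerman–Traxler chair on the face opposite the benzyl group of the dipole-opposed (R)-auxiliary, giving the 2,3-syn (2R,3S) adduct, which is the 7S,8S pattern of the target.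

Step 7
Reactants: 14 (R)-4-benzyl-3-[(2R,3S)-2-{2,6-dimethoxy-4-[(E)-3-methoxy-3-oxoprop-1-enyl]phenoxy}-3-hydroxy-3-(3-methoxy-4-triisopropylsilyloxyphenyl)propanoyl]oxazolidin-2-one
Product: 15 methyl (E)-3-(4-{[(1S,2S)-1,3-dihydroxy-1-(3-methoxy-4-triisopropylsilyloxyphenyl)propan-2-yl]oxy}-3,5-dimethoxyphenyl)prop-2-enoate
Conditions: NaBH4, THF/H2O (4:1), 0 °C → rt
Reagents that add atoms: none
Why: Reductive cleavage of the N-acyloxazolidinone by borohydride is much faster than reduction of the conjugated methyl ester and does not touch either stereocentre.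

Step 8
Reactants: 15 methyl (E)-3-(4-{[(1S,2S)-1,3-dihydroxy-1-(3-methoxy-4-triisopropylsilyloxyphenyl)propan-2-yl]oxy}-3,5-dimethoxyphenyl)prop-2-enoate
Product: 16 (1S,2S)-2-{4-[(E)-3-hydroxyprop-1-enyl]-2,6-dimethoxyphenoxy}-1-(3-methoxy-4-triisopropylsilyloxyphenyl)propane-1,3-diol
Conditions: i-Bu2AlH (5 equiv), CH2Cl2, −78 → −20 °C; aq. potassium sodium tartrate (KNaC4H4O6) work-up
Reagents that add atoms: none
Why: DIBAL-H 1,2-reduction of the enoate gives the E-allylic alcohol without conjugate reduction; the two free hydroxyls only consume extra hydride as aluminium alkoxides.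

Step 9
Reactants: 16 (1S,2S)-2-{4-[(E)-3-hydroxyprop-1-enyl]-2,6-dimethoxyphenoxy}-1-(3-methoxy-4-triisopropylsilyloxyphenyl)propane-1,3-diol
Product: 17 (1S,2S)-1-(4-hydroxy-3-methoxyphenyl)-2-{4-[(E)-3-hydroxyprop-1-enyl]-2,6-dimethoxyphenoxy}propane-1,3-diol
Conditions: Bu4NF, AcOH (1.1 equiv each), THF, 0 °C
Reagents that add atoms: none
Why: Fluoride-mediated desilylation of the aryl silyl ether, buffered with acetic acid so the free para-hydroxybenzyl alcohol never sits in basic or acidic medium.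

**Compound list**
1 | vanillin | COc1cc(C=O)ccc1O | starting material
2 | 3-methoxy-4-(triisopropylsilyloxy)benzaldehyde | COc1cc(C=O)ccc1O[Si](C(C)C)(C(C)C)C(C)C | intermediate
3 | syringaldehyde | COc1cc(C=O)cc(OC)c1O | starting material
4 | tert-butyl bromoacetate | CC(C)(C)OC(=O)CBr | starting material
5 | tert-butyl 2-(4-formyl-2,6-dimethoxyphenoxy)acetate | COc1cc(C=O)cc(OC)c1OCC(=O)OC(C)(C)C | intermediate
6 | methyl (triphenylphosphoranylidene)acetate | COC(=O)C=P(c1ccccc1)(c1ccccc1)c1ccccc1 | starting material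
7 | methyl (E)-3-[4-(2-tert-butoxy-2-oxoethoxy)-3,5-dimethoxyphenyl]prop-2-enoate | COC(=O)/C=C/c1cc(OC)c(OCC(=O)OC(C)(C)C)c(OC)c1 | intermediate
8 | 2-{2,6-dimethoxy-4-[(E)-3-methoxy-3-oxoprop-1-enyl]phenoxy}acetic acid | COC(=O)/C=C/c1cc(OC)c(OCC(=O)O)c(OC)c1 | intermediate
9 | (R)-4-benzyl-2-oxazolidinone | O=C1N[C@H](Cc2ccccc2)CO1 | starting material
10 | mixed pivalic anhydride of acid 8 | COC(=O)/C=C/c1cc(OC)c(OCC(=O)OC(=O)C(C)(C)C)c(OC)c1 | intermediate
11 | (R)-4-benzyl-3-(2-{2,6-dimethoxy-4-[(E)-3-methoxy-3-oxoprop-1-enyl]phenoxy}acetyl)oxazolidin-2-one | COC(=O)/C=C/c1cc(OC)c(OCC(=O)N2[C@H](Cc3ccccc3)COC2=O)c(OC)c1 | intermediate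
12 | Z-dibutylboron enolate of imide 11 | CCCCB(CCCC)O/C(=C\Oc1c(OC)cc(/C=C/C(=O)OC)cc1OC)N1[C@H](Cc2ccccc2)COC1=O | intermediate
13 | O-dibutylboryl aldolate of 14 | COc1cc([C@H](OB(CCCC)CCCC)[C@H](C(=O)N2[C@H](Cc3ccccc3)COC2=O)Oc4c(OC)cc(/C=C/C(=O)OC)cc4OC)ccc1O[Si](C(C)C)(C(C)C)C(C)C | intermediate
14 | (R)-4-benzyl-3-[(2R,3S)-2-{2,6-dimethoxy-4-[(E)-3-methoxy-3-oxoprop-1-enyl]phenoxy}-3-hydroxy-3-(3-methoxy-4-triisopropylsilyloxyphenyl)propanoyl]oxazolidin-2-one | COc1cc([C@H](O)[C@H](C(=O)N2[C@H](Cc3ccccc3)COC2=O)Oc4c(OC)cc(/C=C/C(=O)OC)cc4OC)ccc1O[Si](C(C)C)(C(C)C)C(C)C | intermediate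
15 | methyl (E)-3-(4-{[(1S,2S)-1,3-dihydroxy-1-(3-methoxy-4-triisopropylsilyloxyphenyl)propan-2-yl]oxy}-3,5-dimethoxyphenyl)prop-2-enoate | COc1cc([C@H](O)[C@H](CO)Oc2c(OC)cc(/C=C/C(=O)OC)cc2OC)ccc1O[Si](C(C)C)(C(C)C)C(C)C | intermediate
16 | (1S,2S)-2-{4-[(E)-3-hydroxyprop-1-enyl]-2,6-dimethoxyphenoxy}-1-(3-methoxy-4-triisopropylsilyloxyphenyl)propane-1,3-diol | COc1cc([C@H](O)[C@H](CO)Oc2c(OC)cc(/C=C/CO)cc2OC)ccc1O[Si](C(C)C)(C(C)C)C(C)C | intermediate
17 | (1S,2S)-1-(4-hydroxy-3-methoxyphenyl)-2-{4-[(E)-3-hydroxyprop-1-enyl]-2,6-dimethoxyphenoxy}propane-1,3-diol | COc1cc([C@H](O)[C@H](CO)Oc2c(OC)cc(/C=C/CO)cc2OC)ccc1O | target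

**Step count**
Total steps: 9. Longest linear sequence: 8 steps (3 → 5 → 7 → 8 → 11 → 14 → 15 → 16 → 17); step 1 is the convergent branch.

**Steps most likely to fail, each with a fallback**

(a) Step 6, the boron aldol. The congested 2,6-dimethoxyaryloxy enolate and the extra Lewis-basic ester may slow enolisation or erode the diastereomer ratio. The fallback sets out from acid 8 (with aldehyde 2) and comes back at 15. Acid 8 is coupled with commercial (R)-4-benzyl-1,3-thiazolidine-2-thione (EDC·HCl, DMAP, CH2Cl2) to give the N-acylthiazolidinethione F1. Its chlorotitanium enolate (TiCl4, iPr2NEt, N-methyl-2-pyrrolidinone, CH2Cl2, −78 → 0 °C) adds to 2 in the same syn sense to give the (2R,3S) thiazolidinethione aldol adduct F2, which is separable by chromatography. NaBH4 in THF/EtOH at 0 °C then removes the thiazolidinethione reductively and delivers diol 15.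

(b) Step 7, the reductive auxiliary cleavage. Risks are partial reduction of the enoate, retro-aldol or ring-opening of the oxazolidinone. The fallback sets out from 14 and comes back at 16, bypassing steps 7 and 8. Hydrolysis with LiOH/H2O2 (THF/H2O, 0 °C, Na2SO3 quench) gives the (2R,3S) carboxylic acid F3. Me3SiCHN2 in toluene/MeOH converts it into the dimethyl ester F4. Excess i-Bu2AlH (CH2Cl2, −78 → 0 °C) reduces both methyl esters at once and gives triol 16.

(c) Step 8, DIBAL-H reduction in the presence of the free 1,3-diol. Aluminium alkoxide aggregates may give incomplete or unclean reduction. The fallback sets out from 15 and comes back at 17. The diol is silylated (Et3SiCl, imidazole, DMF) to the bis(triethylsilyl) ether F5. i-Bu2AlH (CH2Cl2, −78 °C) then gives the bis(triethylsilyl) allylic alcohol F6. Bu4NF/AcOH in THF removes the two triethylsilyl groups and the triisopropylsilyl group in one operation and gives target 17.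

**Further compounds**
F1 | step 6 | (R)-4-benzyl-3-(2-{2,6-dimethoxy-4-[(E)-3-methoxy-3-oxoprop-1-enyl]phenoxy}acetyl)-1,3-thiazolidine-2-thione | COC(=O)/C=C/c1cc(OC)c(OCC(=O)N2[C@H](Cc3ccccc3)CSC2=S)c(OC)c1
F2 | step 6 | (R)-4-benzyl-3-[(2R,3S)-2-{2,6-dimethoxy-4-[(E)-3-methoxy-3-oxoprop-1-enyl]phenoxy}-3-hydroxy-3-(3-methoxy-4-triisopropylsilyloxyphenyl)propanoyl]-1,3-thiazolidine-2-thione | COc1cc([C@H](O)[C@H](C(=O)N2[C@H](Cc3ccccc3)CSC2=S)Oc4c(OC)cc(/C=C/C(=O)OC)cc4OC)ccc1O[Si](C(C)C)(C(C)C)C(C)C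
F3 | step 7 | (2R,3S)-2-{2,6-dimethoxy-4-[(E)-3-methoxy-3-oxoprop-1-enyl]phenoxy}-3-hydroxy-3-(3-methoxy-4-triisopropylsilyloxyphenyl)propanoic acid | COc1cc([C@H](O)[C@H](C(=O)O)Oc2c(OC)cc(/C=C/C(=O)OC)cc2OC)ccc1O[Si](C(C)C)(C(C)C)C(C)C
F4 | step 7 | methyl (2R,3S)-2-{2,6-dimethoxy-4-[(E)-3-methoxy-3-oxoprop-1-enyl]phenoxy}-3-hydroxy-3-(3-methoxy-4-triisopropylsilyloxyphenyl)propanoate | COc1cc([C@H](O)[C@H](C(=O)OC)Oc2c(OC)cc(/C=C/C(=O)OC)cc2OC)ccc1O[Si](C(C)C)(C(C)C)C(C)C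
F5 | step 8 | methyl (E)-3-(4-{[(1S,2S)-1,3-bis(triethylsilyloxy)-1-(3-methoxy-4-triisopropylsilyloxyphenyl)propan-2-yl]oxy}-3,5-dimethoxyphenyl)prop-2-enoate | COc1cc([C@H](O[Si](CC)(CC)CC)[C@H](CO[Si](CC)(CC)CC)Oc2c(OC)cc(/C=C/C(=O)OC)cc2OC)ccc1O[Si](C(C)C)(C(C)C)C(C)C
F6 | step 8 | (E)-3-(4-{[(1S,2S)-1,3-bis(triethylsilyloxy)-1-(3-methoxy-4-triisopropylsilyloxyphenyl)propan-2-yl]oxy}-3,5-dimethoxyphenyl)prop-2-en-1-ol | COc1cc([C@H](O[Si](CC)(CC)CC)[C@H](CO[Si](CC)(CC)CC)Oc2c(OC)cc(/C=C/CO)cc2OC)ccc1O[Si](C(C)C)(C(C)C)C(C)C
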